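## The problem

Target **27** is an isoflavanone: a chroman-4-one (benzo ring A fused to pyranone ring C) that carries ring B on C3. Ring B is substituted at five contiguous positions: C1' is bonded to C3, C2' and C3' carry free hydroxyls (a catechol), C4' a methoxy group and C5' a prenyl chain. The only stereocentre is C3 (R). It is benzylic and α to the C4 carbonyl, so no neighbouring centre can control it, and it racemises by enolisation under base and, more slowly, under hot acid. It must therefore be set by a reagent, late, and every later step must stay close to neutral. The catechol is easily oxidised, and the prenyl alkene will not survive hydrogenation, hypochlorite, electrophilic carbenes or hot mineral acid. The three phenols need protection that can be removed without touching C3. The feature that makes the key step possible is that C3 is a single carbon carrying ring B between C2 (an OCH2 group) and C4 (the carbonyl). Taking C3 out with its aryl group joins C2 to C4 and leaves 6-hydroxybenzofuran-3(2H)-one **1**, a commercial five-membered ketone, so C3 plus ring B can be put back as an aryl carbene inserted into an enol derivative of **1**.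

## Retrosynthesis

**27 from 26.** Three O–Si bonds are cut last. Silyl ethers are chosen for all three phenols because they fall to weakly acidic fluoride, which forms neither a phenoxide nor an enolate, so the labile C3 centre of **26** should reach **27** intact. An acid-labile ketal at this stage would need hot aqueous acid, which neither C3 nor the prenyl group should be asked to bear.

**26 from 23 by way of 25.** The C3–H bond, one C2–H bond and, temporarily, a C4–H bond are traced back to the flat, achiral isoflavone **23**. Transfer hydrogenation reduces C2=C3 to the racemic isoflavanone **24**, which equilibrates at C3 and is drained by dynamic kinetic resolution into the cis-alcohol **25**. Reoxidation of C4 then gives **26**. This uses the lability of C3 to set it, and it lets all heavy chemistry take place before a stereocentre exists. The price is one oxidation-state detour.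

**23 from 21 and 22.** The C5'–CH2 bond of the prenyl group is cut to aryl bromide **21** and prenylstannane **22**. The alkene is introduced only after the carbene, hypochlorite and hot-acid steps are over. The bromine serves as a placeholder and can be installed at the very start, where the directing effects in **4** converge on C5.

**21 from 19 by way of 20.** This is a protecting-group exchange at the achiral bromoisoflavone stage. The diphenylmethylene ketal of **19** is what the carbene chemistry needs, but its removal needs hot aqueous acid. That is done on **19**, giving triol **20**, which is then silylated to **21**. It costs one extra step and removes the main hazard from the end game.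

**19 from 3 and 15 (key disconnection).** The C2–C3 and C3–C4 bonds are cut together, removing C3 with ring B attached. What remains is the bis-silyl enol ether **3** of the benzofuranone and arylchlorocarbene **16**, stored as chlorodiazirine **15**. The neighbouring cuts (C3–C1' by cross-coupling of a 3-halochromone, or C2 by formylation of a deoxybenzoin) form one bond each and need a pre-built chromone or deoxybenzoin. Here both bonds to C3 form in one operation and ring A comes from a commercial ketone in one step. The forward reaction must add the carbene only to the enol ether double bond of **3**, then open cyclopropane **17** across the old ring bond to chromenylium ion **18**, which loses its silyl group.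

**3 from 1.** Two O–Si bonds; the ketone is silylated as its enol (through **2**), which is the aromatic 3-silyloxybenzofuran.

**15 from 4 and 6.** The diazirine ring comes from amidinium salt **12** by oxidative N–N bond formation (through **13** and **14**). **12** comes from nitrile **10** (through **11**), and **10** from aldehyde **7** (through **8** and **9**). The ketal carbon of **7** comes from **6** and the catechol of **5**, and the C–Br bond of **5** from bromination of commercial **4**. The ketal is chosen because the carbon next to its oxygens carries no hydrogen, so the carbene has no 1,5 C–H bond to insert into.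

## Roads not taken

**Alternative 1:** The cut is C3–C4.
- **Forward step.** Ring A aldehyde **A2** carries on its phenol oxygen a CH2–CH(SO2Tol)–(ring B) chain with a free 2'-hydroxyl. Base expels sulfinate to give the ring B ortho-quinone methide **A3**. A chiral triazolylidene turns the formyl group into an acyl anion equivalent that adds to the exocyclic methide carbon (6-exo-trig), rearomatises ring B and gives **A1**.
- **Merits.** C3 is set directly at the ketone oxidation level, with the prenyl group already in place and no redox detour. The 2'-hydroxyl of the target is used as the activating group.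
- **Weak points.** The base that releases **A3** and the free carbene is also the base that enolises the α-aryl ketone of **A1**, so the enantiomeric purity must survive the conditions that create it. **A3** has hydrogens on the carbon next to the methide and can decay by a 1,5-hydrogen shift to a 2-vinylphenol. **A2** requires the 2'- and 3'-oxygens of ring B to be told apart and a benzylic sulfone to be built next to an aryl ether. The acetal groups of **A1** still have to be removed with acid from the chiral ketone.
- **Comparison.** This road is better in directness of stereocontrol and saves the reduction/oxidation pair. The chosen plan sets against it a stereo-defining step of a known reaction class, a ring B that needs no differentiation of its catechol oxygens, and an achiral isoflavone on which protecting groups can be changed safely.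

**Alternative 2:** The cut is C2–C3.
- **Forward step.** Aryl diazo ketone **A5** (ring A with an ortho-methoxy group, ring B with prenyl and ketal) is decomposed by dirhodium tetrakis[N-phthaloyl-(S)-tert-leucinate], Rh2(S-PTTL)4, or its enantiomer. The carbene carbon at C3 inserts into a C–H bond of the methoxy group and closes the pyranone ring to **A4**.
- **Merits.** C2 comes from a methyl ether at no cost. The precursor is a classical deoxybenzoin plus a diazo transfer. C3 is set catalytically without a redox detour, and the route is probably two or three steps shorter than the chosen one.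
- **Weak points.** The insertion must form a six-membered ring at a primary C–H bond, where five-membered closure is normally preferred and no such position is offered. The electrophilic carbene also sees the prenyl alkene (cyclopropanation), the phenyl rings of the ketal and ring A (aromatic addition). The new centre is born α to a ketone next to a Lewis-acidic metal. **A4** still carries the diphenylmethylene ketal, whose hydrolysis needs hot acid in the presence of C3 and the prenyl group.
- **Comparison.** This road is shorter. The chosen plan answers with a carbene step in which the only reactive alkene is the intended one, stereocontrol by a separate well-understood step, and removal of the ketal before any sensitive group exists.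

**Alternative 3:** The cuts are C4–C4a and O1–C2.
- **Forward step.** Irradiation of aryl 2-arylacrylate **A7** shifts the acyl group from oxygen to the ortho carbon (photo-Fries). The freed phenol adds to the enone terminus (6-endo-trig oxa-Michael) to give racemic **A6**.
- **Merits.** It is the shortest assembly, from an ester of two simple fragments, with no metal and with the prenyl group in place.
- **Weak points.** The acyl group can go to either ortho position or to the para position of the 3-oxygenated phenyl ester, and only one ortho isomer leads to the 7-oxygenated chromanone. The 2-arylacrylate and the prenyl alkene are themselves photoreactive. C3 arises by protonation and is racemic.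
- **Comparison.** The lack of stereocontrol is not decisive, because a racemic isoflavanone can enter the same dynamic kinetic resolution and reoxidation as the chosen plan. On paper this road would reach that point in fewer steps. The chosen plan sets against it a ring A substitution pattern fixed by the starting ketone, a thermal key step without regioisomers, and robust intermediates. Its own key step, however, is without direct precedent, whereas the photo-Fries shift is known but typically inefficient.

Key step: step 7

Assumption: the sense of induction of RuCl(p-cymene)(TsDPEN) on 3-arylchroman-4-ones is taken to follow that of chroman-4-one and 1-tetralone, the (R,R)-ligand giving the (4R)-alcohol; with hydride delivery anti to the aryl group this is the cis-(3R,4R)-alcohol.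

Abbreviations: TBS = tert-butyldimethylsilyl; ArB = 6-bromo-7-methoxy-2,2-diphenyl-1,3-benzodioxol-4-yl; DMP = Dess–Martin periodinane.

## Route

Step 1
Reactants: 1 6-hydroxy-1-benzofuran-3(2H)-one
Product: 3 3,6-bis[(tert-butyldimethylsilyl)oxy]-1-benzofuran, via mono-silyl ether 2 (not isolated)
Conditions: TBSOTf, Et3N, CH2Cl2, 0 °C to rt; non-aqueous work-up
Reagents that add atoms: tert-butyldimethylsilyl trifluoromethanesulfonate, CC(C)(C)[Si](C)(C)OS(=O)(=O)C(F)(F)F
Why: Silylation of the phenol, then soft enolisation and O-silylation of the ketone (silyl enol ether formation); the enol form is the aromatic 3-silyloxybenzofuran, which drives the second silylation.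

Step 2
Reactants: 4 2,3-dihydroxy-4-methoxybenzaldehyde
Product: 5 5-bromo-2,3-dihydroxy-4-methoxybenzaldehyde
Conditions: Br2, NaOAc, AcOH, rt
Reagents that add atoms: bromine, BrBr
Why: Electrophilic aromatic bromination; C5 is para to the 2-hydroxyl, ortho to the methoxy group and meta to the formyl group, whereas C6, the only other free position, is ortho to the deactivating formyl group.

Step 3
Reactants: 5 5-bromo-2,3-dihydroxy-4-methoxybenzaldehyde, 6 dichlorodiphenylmethane
Product: 7 6-bromo-7-methoxy-2,2-diphenyl-1,3-benzodioxole-4-carbaldehyde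
Conditions: Ph2O, 175 °C, N2 stream
Reagents that add atoms: none
Why: Double displacement of chloride by the two catechol oxygens gives the five-membered diphenylmethylene ketal, a standard catechol protection that leaves no C–H bond on the carbon next to oxygen.

Step 4
Reactants: 7 6-bromo-7-methoxy-2,2-diphenyl-1,3-benzodioxole-4-carbaldehyde
Product: 10 6-bromo-7-methoxy-2,2-diphenyl-1,3-benzodioxole-4-carbonitrile, via aldimine 8 (not isolated), via N-iodoaldimine 9 (not isolated)
Conditions: I2, aq. NH3, THF, rt
Reagents that add atoms: ammonia, N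
Why: Oxidative conversion of an aldehyde into a nitrile: condensation with ammonia, N-iodination and loss of HI; the mildly basic medium leaves the ketal and the aryl bromide untouched.

Step 5
Reactants: 10 6-bromo-7-methoxy-2,2-diphenyl-1,3-benzodioxole-4-carbonitrile
Product: 12 6-bromo-7-methoxy-2,2-diphenyl-1,3-benzodioxole-4-carboximidamide hydrochloride, via lithium bis-silylamidinate 11 (not isolated)
Conditions: LiN(SiMe3)2, THF, 0 °C to rt; then HCl (4 M in 1,4-dioxane), 0 °C
Reagents that add atoms: lithium bis(trimethylsilyl)amide, [Li+].C[Si](C)(C)[N-][Si](C)(C)C; hydrogen chloride, Cl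
Why: Addition of the silylamide to the nitrile and N-to-N silyl shift, then anhydrous acid removes both silyl groups and precipitates the amidinium salt; the standard nitrile-to-amidine conversion, and an amide base does not exchange the aryl bromide.

Step 6
Reactants: 12 6-bromo-7-methoxy-2,2-diphenyl-1,3-benzodioxole-4-carboximidamide hydrochloride
Product: 15 3-(6-bromo-7-methoxy-2,2-diphenyl-1,3-benzodioxol-4-yl)-3-chloro-3H-diazirine, via dichloroamidine 13 (not isolated), via N-chlorodiazirine 14 (not isolated)
Conditions: aq. NaOCl, LiCl, DMSO/pentane, 0 °C to rt; kept cold and dark, used at once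
Reagents that add atoms: sodium hypochlorite, [Na+].[O-]Cl
Why: Graham oxidation: double N-chlorination, base-induced N–N bond formation and shift of chlorine from nitrogen to carbon by way of chloride; the standard route to 3-aryl-3-chlorodiazirines.

Step 7
Reactants: 3 3,6-bis[(tert-butyldimethylsilyl)oxy]-1-benzofuran, 15 3-(6-bromo-7-methoxy-2,2-diphenyl-1,3-benzodioxol-4-yl)-3-chloro-3H-diazirine
Product: 19 3-(6-bromo-7-methoxy-2,2-diphenyl-1,3-benzodioxol-4-yl)-7-[(tert-butyldimethylsilyl)oxy]-4H-chromen-4-one, via arylchlorocarbene 16 (not isolated), via chlorocyclopropane 17 (not isolated), via silyloxychromenylium chloride 18 (not isolated)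
Conditions: 15 added slowly to 3 (excess), Na2CO3, MeCN, 45 °C, dark
Reagents that add atoms: none
Why: Proposed new method: Gentle thermolysis of 15 expels N2 and gives singlet arylchlorocarbene 16, which adds in a [2+1] fashion to the C2=C3 bond of 3, the only doubly oxygen-substituted and by far the most nucleophilic π bond present, to give chlorocyclopropane 17. Ionisation of the benzylic C–Cl bond, helped by the electron-rich aryl group, is coupled to disrotatory opening of the cyclopropane bond opposite the departing chloride, which is the old C2–C3 ring bond, so the five-membered ring expands to the aromatic 4-silyloxychromenylium ion 18 with the carbene carbon, ring B attached, between the former C2 and C3. Chloride then removes the silyl group from the C4 oxygen and releases the chromone carbonyl of 19, while the less activated aryl silyl ether at C7 stays. The closest known reaction types are the Ciamician–Dennstedt-type insertion of chlorodiazirine-derived arylchlorocarbenes into indoles and pyrroles, the dihalocarbene expansion of benzofuran to 3-halochromenes and the dihalocarbene ring expansion of cyclic silyl enol ethers to 2-haloenones; their combination on a benzofuranone silyl enol ether is not known. The pyranone ring is closed by one-carbon ring expansion (cheletropic addition followed by 2π-electrocyclic opening), not by an end-to-end cyclisation. No stereocentre survives, because the cyclopropane centres of 17 are destroyed on opening, so the orientation of chlorine affects only the rate (endo chloride opens in concert, exo chloride after ionisation to the aryl-stabilised cyclopropyl cation). The step needs chemoselectivity for the enol ether over the benzo rings and over the carbene's own substituents; this is secured by the electron richness of that bond, by the ketal having no C–H bond on the carbon next to oxygen, and by slow addition of 15 to excess 3, which suppresses azine and carbene-dimer formation.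

Step 8
Reactants: 19 3-(6-bromo-7-methoxy-2,2-diphenyl-1,3-benzodioxol-4-yl)-7-[(tert-butyldimethylsilyl)oxy]-4H-chromen-4-one
Product: 20 3-(5-bromo-2,3-dihydroxy-4-methoxyphenyl)-7-hydroxy-4H-chromen-4-one
Conditions: 6 M aq. HCl, 1,4-dioxane, 80 °C
Reagents that add atoms: none
Why: Acid-catalysed ketal hydrolysis through the diphenyl(aryloxy)carbenium ion, with protodesilylation of the aryl silyl ether; the bromoisoflavone is achiral and has no acid-sensitive group, so the harsh deprotection is placed here, before the prenyl group and C3 exist.

Step 9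
Reactants: 20 3-(5-bromo-2,3-dihydroxy-4-methoxyphenyl)-7-hydroxy-4H-chromen-4-one
Product: 21 3-{5-bromo-2,3-bis[(tert-butyldimethylsilyl)oxy]-4-methoxyphenyl}-7-[(tert-butyldimethylsilyl)oxy]-4H-chromen-4-one
Conditions: TBSCl, imidazole, DMAP (cat.), DMF, rt to 40 °C
Reagents that add atoms: tert-butyldimethylsilyl chloride, CC(C)(C)[Si](C)(C)Cl
Why: Imidazole-promoted silylation of phenols; all three hydroxyls get the same group, so the end game needs a single fluoride treatment.

Step 10
Reactants: 21 3-{5-bromo-2,3-bis[(tert-butyldimethylsilyl)oxy]-4-methoxyphenyl}-7-[(tert-butyldimethylsilyl)oxy]-4H-chromen-4-one, 22 tributyl(3-methylbut-2-en-1-yl)stannane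
Product: 23 3-{2,3-bis[(tert-butyldimethylsilyl)oxy]-4-methoxy-5-(3-methylbut-2-en-1-yl)phenyl}-7-[(tert-butyldimethylsilyl)oxy]-4H-chromen-4-one
Conditions: Pd(PPh3)4 (cat., zerovalent palladium), toluene, 110 °C, degassed
Reagents that add atoms: none
Why: Stille coupling: oxidative addition into the C5'–Br bond, transmetallation with the prenylstannane and reductive elimination at the less hindered allyl terminus give the linear prenyl arene; the neutral, fluoride-free medium keeps the aryl silyl ethers.

Step 11
Reactants: 23 3-{2,3-bis[(tert-butyldimethylsilyl)oxy]-4-methoxy-5-(3-methylbut-2-en-1-yl)phenyl}-7-[(tert-butyldimethylsilyl)oxy]-4H-chromen-4-one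
Product: 25 (3R,4R)-3-{2,3-bis[(tert-butyldimethylsilyl)oxy]-4-methoxy-5-(3-methylbut-2-en-1-yl)phenyl}-7-[(tert-butyldimethylsilyl)oxy]-3,4-dihydro-2H-chromen-4-ol (cis), via racemic isoflavanone 24 (not isolated)
Conditions: RuCl(p-cymene)[(R,R)-TsDPEN] (cat., divalent ruthenium), HCO2H/Et3N (5:2), EtOAc, 40 °C
Reagents that add atoms: none
Why: Noyori–Ikariya transfer hydrogenation with dynamic kinetic resolution, a known transformation of isoflavones: the ruthenium hydride first reduces C2=C3 to racemic 24, whose C3 epimerises through the enol under Et3N. The (R,R)-catalyst then reduces the (3R)-ketone faster, delivering hydride to C4 anti to the aryl group, so C3 and C4 are both set by the catalyst and the cis relationship follows from the aryl group; the isolated prenyl alkene is not touched.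

Step 12
Reactants: 25 (3R,4R)-3-{2,3-bis[(tert-butyldimethylsilyl)oxy]-4-methoxy-5-(3-methylbut-2-en-1-yl)phenyl}-7-[(tert-butyldimethylsilyl)oxy]-3,4-dihydro-2H-chromen-4-ol
Product: 26 (3R)-3-{2,3-bis[(tert-butyldimethylsilyl)oxy]-4-methoxy-5-(3-methylbut-2-en-1-yl)phenyl}-7-[(tert-butyldimethylsilyl)oxy]-2,3-dihydro-4H-chromen-4-one
Conditions: DMP, NaHCO3, CH2Cl2, 0 °C
Reagents that add atoms: none
Why: Dess–Martin oxidation of the benzylic alcohol removes the auxiliary C4 centre; with bicarbonate buffer and low temperature no base strong enough to enolise the new α-aryl ketone is present, so C3 keeps its R configuration.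

Step 13
Reactants: 26 (3R)-3-{2,3-bis[(tert-butyldimethylsilyl)oxy]-4-methoxy-5-(3-methylbut-2-en-1-yl)phenyl}-7-[(tert-butyldimethylsilyl)oxy]-2,3-dihydro-4H-chromen-4-one
Product: 27 (3R)-3-[2,3-dihydroxy-4-methoxy-5-(3-methylbut-2-en-1-yl)phenyl]-7-hydroxy-2,3-dihydro-4H-chromen-4-one
Conditions: HF·pyridine, pyridine/THF, 0 °C to rt, argon; pH 7 buffer work-up
Reagents that add atoms: none
Why: Fluoride cleavage of the three aryl silyl ethers with a weakly acidic reagent; neither phenoxide nor enolate is formed, so C3 and the catechol should be preserved, and the prenyl alkene is inert to the diluted reagent.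

## Compound list

1 | 6-hydroxy-1-benzofuran-3(2H)-one | O=C1COc2cc(O)ccc21 | starting material
2 | 6-[(tert-butyldimethylsilyl)oxy]-1-benzofuran-3(2H)-one | O=C1COc2cc(O[Si](C)(C)C(C)(C)C)ccc21 | intermediate
3 | 3,6-bis[(tert-butyldimethylsilyl)oxy]-1-benzofuran | CC(C)(C)[Si](C)(C)Oc1ccc2c(O[Si](C)(C)C(C)(C)C)coc2c1 | intermediate
4 | 2,3-dihydroxy-4-methoxybenzaldehyde | COc1ccc(C=O)c(O)c1O | starting material
5 | 5-bromo-2,3-dihydroxy-4-methoxybenzaldehyde | COc1c(Br)cc(C=O)c(O)c1O | intermediate
6 | dichlorodiphenylmethane | ClC(Cl)(c1ccccc1)c1ccccc1 | starting material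
7 | 6-bromo-7-methoxy-2,2-diphenyl-1,3-benzodioxole-4-carbaldehyde | COc1c(Br)cc(C=O)c2OC(c3ccccc3)(c3ccccc3)Oc12 | intermediate
8 | 1-(ArB)methanimine (N-unsubstituted aldimine of 7) | COc1c(Br)cc(C=N)c2OC(c3ccccc3)(c3ccccc3)Oc12 | intermediate
9 | N-iodo-1-(ArB)methanimine | COc1c(Br)cc(C=NI)c2OC(c3ccccc3)(c3ccccc3)Oc12 | intermediate
10 | 6-bromo-7-methoxy-2,2-diphenyl-1,3-benzodioxole-4-carbonitrile | COc1c(Br)cc(C#N)c2OC(c3ccccc3)(c3ccccc3)Oc12 | intermediate
11 | lithium N,N'-bis(trimethylsilyl)-6-bromo-7-methoxy-2,2-diphenyl-1,3-benzodioxole-4-carboximidamidate | COc1c(Br)cc(C(=N[Si](C)(C)C)[N-][Si](C)(C)C)c2OC(c3ccccc3)(c3ccccc3)Oc12.[Li+] | intermediate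
12 | 6-bromo-7-methoxy-2,2-diphenyl-1,3-benzodioxole-4-carboximidamide hydrochloride | COc1c(Br)cc(C(N)=[NH2+])c2OC(c3ccccc3)(c3ccccc3)Oc12.[Cl-] | intermediate
13 | N,N'-dichloro-6-bromo-7-methoxy-2,2-diphenyl-1,3-benzodioxole-4-carboximidamide | COc1c(Br)cc(C(NCl)=NCl)c2OC(c3ccccc3)(c3ccccc3)Oc12 | intermediate
14 | 3-(ArB)-1-chloro-1H-diazirine | COc1c(Br)cc(C2=NN2Cl)c2OC(c3ccccc3)(c3ccccc3)Oc12 | intermediate
15 | 3-(6-bromo-7-methoxy-2,2-diphenyl-1,3-benzodioxol-4-yl)-3-chloro-3H-diazirine | COc1c(Br)cc(C2(Cl)N=N2)c2OC(c3ccccc3)(c3ccccc3)Oc12 | intermediate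
16 | (6-bromo-7-methoxy-2,2-diphenyl-1,3-benzodioxol-4-yl)chlorocarbene | COc1c(Br)cc([C]Cl)c2OC(c3ccccc3)(c3ccccc3)Oc12 | intermediate
17 | 1-(ArB)-1-chloro-4,6b-bis[(tert-butyldimethylsilyl)oxy]-1a,6b-dihydro-1H-cyclopropa[b][1]benzofuran (racemic, either orientation of chlorine) | COc1c(Br)cc(C2(Cl)C3Oc4cc(O[Si](C)(C)C(C)(C)C)ccc4C23O[Si](C)(C)C(C)(C)C)c2OC(c3ccccc3)(c3ccccc3)Oc12 | intermediate
18 | 3-(ArB)-4,7-bis[(tert-butyldimethylsilyl)oxy]chromenylium chloride | COc1c(Br)cc(-c2c[o+]c3cc(O[Si](C)(C)C(C)(C)C)ccc3c2O[Si](C)(C)C(C)(C)C)c2OC(c3ccccc3)(c3ccccc3)Oc12.[Cl-] | intermediate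
19 | 3-(6-bromo-7-methoxy-2,2-diphenyl-1,3-benzodioxol-4-yl)-7-[(tert-butyldimethylsilyl)oxy]-4H-chromen-4-one | COc1c(Br)cc(-c2coc3cc(O[Si](C)(C)C(C)(C)C)ccc3c2=O)c2OC(c3ccccc3)(c3ccccc3)Oc12 | intermediate
20 | 3-(5-bromo-2,3-dihydroxy-4-methoxyphenyl)-7-hydroxy-4H-chromen-4-one | COc1c(Br)cc(-c2coc3cc(O)ccc3c2=O)c(O)c1O | intermediate
21 | 3-{5-bromo-2,3-bis[(tert-butyldimethylsilyl)oxy]-4-methoxyphenyl}-7-[(tert-butyldimethylsilyl)oxy]-4H-chromen-4-one | COc1c(Br)cc(-c2coc3cc(O[Si](C)(C)C(C)(C)C)ccc3c2=O)c(O[Si](C)(C)C(C)(C)C)c1O[Si](C)(C)C(C)(C)C | intermediate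
22 | tributyl(3-methylbut-2-en-1-yl)stannane | CCCC[Sn](CCCC)(CCCC)CC=C(C)C | starting material
23 | 3-{2,3-bis[(tert-butyldimethylsilyl)oxy]-4-methoxy-5-(3-methylbut-2-en-1-yl)phenyl}-7-[(tert-butyldimethylsilyl)oxy]-4H-chromen-4-one | COc1c(CC=C(C)C)cc(-c2coc3cc(O[Si](C)(C)C(C)(C)C)ccc3c2=O)c(O[Si](C)(C)C(C)(C)C)c1O[Si](C)(C)C(C)(C)C | intermediate
24 | racemic 3-{2,3-bis[(tert-butyldimethylsilyl)oxy]-4-methoxy-5-(3-methylbut-2-en-1-yl)phenyl}-7-[(tert-butyldimethylsilyl)oxy]-2,3-dihydro-4H-chromen-4-one | COc1c(CC=C(C)C)cc(C2COc3cc(O[Si](C)(C)C(C)(C)C)ccc3C2=O)c(O[Si](C)(C)C(C)(C)C)c1O[Si](C)(C)C(C)(C)C | intermediate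
25 | (3R,4R)-3-{2,3-bis[(tert-butyldimethylsilyl)oxy]-4-methoxy-5-(3-methylbut-2-en-1-yl)phenyl}-7-[(tert-butyldimethylsilyl)oxy]-3,4-dihydro-2H-chromen-4-ol (cis) | COc1c(CC=C(C)C)cc([C@@H]2COc3cc(O[Si](C)(C)C(C)(C)C)ccc3[C@@H]2O)c(O[Si](C)(C)C(C)(C)C)c1O[Si](C)(C)C(C)(C)C | intermediate
26 | (3R)-3-{2,3-bis[(tert-butyldimethylsilyl)oxy]-4-methoxy-5-(3-methylbut-2-en-1-yl)phenyl}-7-[(tert-butyldimethylsilyl)oxy]-2,3-dihydro-4H-chromen-4-one | COc1c(CC=C(C)C)cc([C@@H]2COc3cc(O[Si](C)(C)C(C)(C)C)ccc3C2=O)c(O[Si](C)(C)C(C)(C)C)c1O[Si](C)(C)C(C)(C)C | intermediate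
27 | (3R)-3-[2,3-dihydroxy-4-methoxy-5-(3-methylbut-2-en-1-yl)phenyl]-7-hydroxy-2,3-dihydro-4H-chromen-4-one | COc1c(CC=C(C)C)cc([C@@H]2COc3cc(O)ccc3C2=O)c(O)c1O | target

## Step count and risks

Total step count: 13.
Longest linear sequence: 12 steps (from 4 through steps 2 to 13); step 1 is the only step of the short branch.

Least certain steps:

**Step 7 (key step).**
- **What may go wrong.** Unproductive decay of the carbene (azine formation with unreacted diazirine, dimerisation, capture by traces of water) may outrun addition to the enol ether. Premature loss of the enol silyl group may open the cyclopropane in the wrong sense. The electron-rich diazirine may also decompose before use, so the step depends on the quality of 15 from step 6.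
- **Fallback (known chemistry).** It sets out from aldehyde 7. Claisen–Schmidt condensation (KOH, EtOH) with 1-[2-hydroxy-4-(methoxymethoxy)phenyl]ethan-1-one F1 should give the 2'-hydroxychalcone F2. Tl(NO3)3·3H2O (trivalent thallium) in MeOH/HC(OMe)3 then brings about the oxidative 1,2-shift of the electron-rich ring B to the β-keto dimethyl acetal F3. Warm aqueous HCl in dioxane closes the chromone ring and removes the methoxymethyl group and the ketal in the same operation, so the sequence rejoins the route at 20. It also bypasses steps 4 to 6 and therefore covers a diazirine that cannot be made or stored.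

**Step 10.**
- **What may go wrong.** Coupling at the wrong allyl terminus would give the 1,1-dimethylallyl isomer. Oxidative addition into the electron-rich, ortho-substituted C–Br bond may be slow and let the stannane homocouple.
- **Fallback.** From 21, Stille coupling with allyltributylstannane (Pd(PPh3)4) should give the 5'-allyl isoflavone F4, where the two allyl termini lead to the same product. Cross-metathesis with 2-methylbut-2-ene using the second-generation Grubbs catalyst RuCl2(=CHPh)(PCy3)(H2IMes) then gives 23.

**Step 11.**
- **What may go wrong.** The crowded 2'-silyloxy aryl group may slow conjugate reduction or C3 epimerisation relative to ketone reduction, which would lower the selectivity of the dynamic resolution. The formate/amine medium may also strip the C7 silyl ether.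
- **Fallback.** From 23, conjugate reduction with i-Bu2AlH at −78 °C should give racemic 24 as an isolated compound. Preparative chromatography on a chiral stationary phase then gives the (3R)-enantiomer, which is 26. The (3S)-enantiomer F5 is re-equilibrated with Et3N to 24 and recycled. The route is rejoined at 26 and step 12 is not needed.

**Step 13.**
- **What may go wrong.** Partial racemisation at C3 through enolisation during the removal of three silyl groups, or slow cleavage at the crowded 2',3'-positions that forces longer exposure.
- **Fallback.** Acetal protection replaces silyl protection. From 20, MOMCl/i-Pr2NEt should give the tris(methoxymethyl) ether F6, and Stille coupling with 22 the prenyl isoflavone F7. Transfer hydrogenation as in step 11 gives the cis-(3R,4R)-alcohol F8, and DMP oxidation the (3R)-isoflavanone tris(methoxymethyl) ether F9. Dilute HCl in MeOH at 0 °C to rt then removes the acetals without any basic species and gives 27.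

**Step 2.**
- **What may go wrong.** Oxidation of the free catechol by bromine, or bromination at C6.
- **Fallback.** The order is reversed: from 4, ketalisation with 6 (as in step 3) gives 7-methoxy-2,2-diphenyl-1,3-benzodioxole-4-carbaldehyde F10. Bromination with N-bromosuccinimide in MeCN, ortho to the methoxy group and para to a ketal oxygen, then gives 7.

## Further compounds

F1 | step 7 | 1-[2-hydroxy-4-(methoxymethoxy)phenyl]ethan-1-one | CC(=O)c1ccc(OCOC)cc1O
F2 | step 7 | (E)-3-(6-bromo-7-methoxy-2,2-diphenyl-1,3-benzodioxol-4-yl)-1-[2-hydroxy-4-(methoxymethoxy)phenyl]prop-2-en-1-one | COCOc1ccc(C(=O)/C=C/c2cc(Br)c(OC)c3OC(c4ccccc4)(c4ccccc4)Oc23)c(O)c1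
F3 | step 7 | racemic 2-(6-bromo-7-methoxy-2,2-diphenyl-1,3-benzodioxol-4-yl)-1-[2-hydroxy-4-(methoxymethoxy)phenyl]-3,3-dimethoxypropan-1-one | COCOc1ccc(C(=O)C(C(OC)OC)c2cc(Br)c(OC)c3OC(c4ccccc4)(c4ccccc4)Oc23)c(O)c1
F4 | step 10 | 3-{2,3-bis[(tert-butyldimethylsilyl)oxy]-4-methoxy-5-(prop-2-en-1-yl)phenyl}-7-[(tert-butyldimethylsilyl)oxy]-4H-chromen-4-one | COc1c(CC=C)cc(-c2coc3cc(O[Si](C)(C)C(C)(C)C)ccc3c2=O)c(O[Si](C)(C)C(C)(C)C)c1O[Si](C)(C)C(C)(C)C
F5 | step 11 | (3S)-3-{2,3-bis[(tert-butyldimethylsilyl)oxy]-4-methoxy-5-(3-methylbut-2-en-1-yl)phenyl}-7-[(tert-butyldimethylsilyl)oxy]-2,3-dihydro-4H-chromen-4-one | COc1c(CC=C(C)C)cc([C@H]2COc3cc(O[Si](C)(C)C(C)(C)C)ccc3C2=O)c(O[Si](C)(C)C(C)(C)C)c1O[Si](C)(C)C(C)(C)C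
F6 | step 13 | 3-[5-bromo-4-methoxy-2,3-bis(methoxymethoxy)phenyl]-7-(methoxymethoxy)-4H-chromen-4-one | COc1c(Br)cc(-c2coc3cc(OCOC)ccc3c2=O)c(OCOC)c1OCOC
F7 | step 13 | 3-[4-methoxy-2,3-bis(methoxymethoxy)-5-(3-methylbut-2-en-1-yl)phenyl]-7-(methoxymethoxy)-4H-chromen-4-one | COc1c(CC=C(C)C)cc(-c2coc3cc(OCOC)ccc3c2=O)c(OCOC)c1OCOC
F8 | step 13 | (3R,4R)-3-[4-methoxy-2,3-bis(methoxymethoxy)-5-(3-methylbut-2-en-1-yl)phenyl]-7-(methoxymethoxy)-3,4-dihydro-2H-chromen-4-ol | COc1c(CC=C(C)C)cc([C@@H]2COc3cc(OCOC)ccc3[C@@H]2O)c(OCOC)c1OCOC
F9 | step 13 | (3R)-3-[4-methoxy-2,3-bis(methoxymethoxy)-5-(3-methylbut-2-en-1-yl)phenyl]-7-(methoxymethoxy)-2,3-dihydro-4H-chromen-4-one | COc1c(CC=C(C)C)cc([C@@H]2COc3cc(OCOC)ccc3C2=O)c(OCOC)c1OCOC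
F10 | step 2 | 7-methoxy-2,2-diphenyl-1,3-benzodioxole-4-carbaldehyde | COc1ccc(C=O)c2OC(c3ccccc3)(c3ccccc3)Oc12
A1 | alternative 1 | (3R)-3-[2-hydroxy-4-methoxy-3-(methoxymethoxy)-5-(3-methylbut-2-en-1-yl)phenyl]-7-(methoxymethoxy)-2,3-dihydro-4H-chromen-4-one | COc1c(CC=C(C)C)cc([C@@H]2COc3cc(OCOC)ccc3C2=O)c(O)c1OCOC
A2 | alternative 1 | racemic 2-{2-[2-hydroxy-4-methoxy-3-(methoxymethoxy)-5-(3-methylbut-2-en-1-yl)phenyl]-2-(4-methylbenzenesulfonyl)ethoxy}-4-(methoxymethoxy)benzaldehyde | COCOc1ccc(C=O)c(OCC(c2cc(CC=C(C)C)c(OC)c(OCOC)c2O)S(=O)(=O)c2ccc(C)cc2)c1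
A3 | alternative 1 | ring B ortho-quinone methide: 2-{2-[3-methoxy-2-(methoxymethoxy)-4-(3-methylbut-2-en-1-yl)-6-oxocyclohexa-2,4-dien-1-ylidene]ethoxy}-4-(methoxymethoxy)benzaldehyde | O=C1C(OCOC)=C(OC)C(CC=C(C)C)=CC1=CCOc1cc(OCOC)ccc1C=O
A4 | alternative 2 | (3R)-7-[(tert-butyldimethylsilyl)oxy]-3-[7-methoxy-6-(3-methylbut-2-en-1-yl)-2,2-diphenyl-1,3-benzodioxol-4-yl]-2,3-dihydro-4H-chromen-4-one | COc1c(CC=C(C)C)cc([C@@H]2COc3cc(O[Si](C)(C)C(C)(C)C)ccc3C2=O)c2OC(c3ccccc3)(c3ccccc3)Oc12
A5 | alternative 2 | 1-{4-[(tert-butyldimethylsilyl)oxy]-2-methoxyphenyl}-2-diazo-2-[7-methoxy-6-(3-methylbut-2-en-1-yl)-2,2-diphenyl-1,3-benzodioxol-4-yl]ethan-1-one | COc1cc(O[Si](C)(C)C(C)(C)C)ccc1C(=O)C(=[N+]=[N-])c1cc(CC=C(C)C)c(OC)c2OC(c3ccccc3)(c3ccccc3)Oc12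
A6 | alternative 3 | racemic 3-[4-methoxy-2,3-bis(methoxymethoxy)-5-(3-methylbut-2-en-1-yl)phenyl]-7-(methoxymethoxy)-2,3-dihydro-4H-chromen-4-one | COCOc1ccc2c(c1)OCC(c1cc(CC=C(C)C)c(OC)c(OCOC)c1OCOC)C2=O
A7 | alternative 3 | 3-(methoxymethoxy)phenyl 2-[4-methoxy-2,3-bis(methoxymethoxy)-5-(3-methylbut-2-en-1-yl)phenyl]prop-2-enoate | C=C(C(=O)Oc1cccc(OCOC)c1)c1cc(CC=C(C)C)c(OC)c(OCOC)c1OCOC
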